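At early times target only climbs, but the cedar run then turns: after 3.00 h its substrate stays between 17.3% and 19.5% while target sinks. So one molecule of substrate meets two forks: it becomes target, and that target must then last until the end of the run.

| flask | substrate | partner | temperature | remark | time |
|---|---|---|---|---|---|
| birch | 12 mM | 1.5 equiv | 85 °C | run made earlier |  |
| cedar | 12 mM | 0.75 equiv | 100 °C | run made earlier |  |
| oak | 12 mM | 1.1 equiv | 85 °C | run made earlier |  |
| alder | 6 mM | 1.5 equiv | 100 °C | run made earlier |  |
| epsilon | 12 mM | 1.50 equiv (fed, over 5.0 h) | 100 °C | all else is in the flask from the start; the feed brings no volume worth counting | 8.0 h |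
| beta | 12 mM (fed, over 5.0 h) | 1.50 equiv | 100 °C | all else is in the flask from the start; the feed brings no volume worth counting | 8.0 h |
| zeta | 12 mM | 1.50 equiv (fed, over 5.0 h) |  | the addition at 60 °C, then warmed to 100 °C; the feed brings no volume worth counting | 8.0 h |
| delta | 12 mM | 1.50 equiv | 100 °C | everything together at the start | 8.0 h |

| run | time / h | target / % | substrate / % |
|---|---|---|---|
| birch | 0.833 | 6.7 | 85.5 |
| birch | 1.33 | 14.5 | 79.7 |
| birch | 2.00 | 20.8 | 71.3 |
| birch | 3.00 | 30.4 | 59.7 |
| birch | 4.00 | 34.9 | 51.8 |
| birch | 6.00 | 44.9 | 36.3 |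
| birch | 10.0 | 42.5 | 21.5 |
| cedar | 0.417 | 15.3 | 69.5 |
| cedar | 1.33 | 34.5 | 35.5 |
| cedar | 2.50 | 34.3 | 22.1 |
| cedar | 3.00 | 32.2 | 19.1 |
| cedar | 5.00 | 24.9 | 17.3 |
| cedar | 6.00 | 21.0 | 17.9 |
| cedar | 8.00 | 17.2 | 19.5 |
| oak | 1.33 | 13.4 | 79.6 |
| oak | 2.00 | 21.2 | 72.2 |
| oak | 3.00 | 27.0 | 59.2 |
| oak | 5.00 | 37.0 | 43.4 |
| oak | 6.00 | 41.3 | 38.4 |
| oak | 10.0 | 41.9 | 20.0 |
| oak | 15.0 | 33.2 | 16.1 |
| alder | 1.50 | 42.4 | 30.9 |
| alder | 3.00 | 45.4 | 14.9 |
| alder | 5.00 | 39.0 | 8.7 |
| alder | 6.00 | 35.7 | 5.9 |
| alder | 8.00 | 30.4 | 8.4 |

(standard deviation of a reading: 1 percentage point)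

- the flask with the highest amount of target, in percent of the substrate charged ("all alike" if they lie within 1.5 percentage points) (epsilon / beta / zeta / delta / all alike)
- final target, as a percentage of the substrate charged, in epsilon
- final target, as a percentage of the substrate charged, in beta
- final target, as a percentage of the substrate charged, in zeta
- final target, as a percentage of the substrate charged, in delta

- the numbers in the tables scatter by 1 percentage point (one standard deviation)

Let k_T be the first-order constant of target loss, and let S = exp(−k_T·Δt) be the chance that target made a time Δt before the end still stands at the end.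

Each given number is tried in turn for what an error in it does to S. The partner charge, 1.50 equiv, is the same in epsilon, beta, zeta and delta and does not enter S. Substrate in alder is down to 30.9% at 1.50 h, a time shorter than the warm stretch of zeta, 3.00 h, so an error in the substrate rate moves the birth of target within that stretch. A fractional error in k_T shifts S, as a fraction of itself, by k_T·Δt times that fraction.

Cedar gives the number. Target in cedar falls from 32.2% to 17.2% between 3.00 h and 8.00 h, so the first-order constant of target loss reads 0.125 h⁻¹, with the scatter of those readings. The multiplier k_T·Δt is 1.00 over 8.0 h and 0.375 over the warm stretch.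

The reckoning here assumes that zeta makes its target after warming from 60 °C, so target born at the moment of warming has S = 0.686. In delta, hot from the start, target born at the start has S = 0.367. So zeta should beat delta; S does not place beta.

The forecast names beta, with epsilon 28%, beta 38%, zeta 37% and delta 26%, and says of zeta “so it stops near the peak”.

The simulation gives zeta the most target: epsilon 37.7%, beta 15.0%, zeta 44.0%, delta 27.3%.

    target ⇌ isomer of the product (K = 2.30, k = 0.00520 min⁻¹, Ea = 128 kJ mol⁻¹, ΔH = −40.0 kJ mol⁻¹)
    open intermediate + second intermediate → target (k = 9.50 M⁻¹ min⁻¹, Ea = 69.0 kJ mol⁻¹)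
    partner → second intermediate (k = 0.240 min⁻¹, Ea = 106 kJ mol⁻¹)
    substrate ⇌ open intermediate (K = 1.50, k = 0.0160 min⁻¹, Ea = 126 kJ mol⁻¹, ΔH = −22.0 kJ mol⁻¹)
    2 second intermediate → homo product (k = 0.680 M⁻¹ min⁻¹, Ea = 64.0 kJ mol⁻¹)
    (constants at 100 °C)

In delta, the half-life of target by conversion into isomer of the product, forward step alone, is 2.2 h, short against the 8.0 h of the run, and delta ends with 27.3% target beside 52.6% isomer of the product. Zeta, with 1.10% target at the change of temperature, ends with 44.0% target beside 30.4% isomer of the product, so target is 0.591 of the two together, against S = 0.686. For the neighbour of beta with 0.380 equiv of partner, target born at the start has S = 0.367. Computed, that neighbour holds 8.64% target beside 15.2% isomer of the product, so target is 0.362 of the two together.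

The data stem from a simulated flask with made-up constants, and the scatter is random.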